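**Strategy.** The 2(5H)-furanone ring is disconnected at the lactone O1–C5 bond and the C3=C4 enol-ether double bond. This exploits the fact that quaternary C5 and aryl-bearing C4 are the α-carbon and the ketone carbon of a β-keto ester. In the key step the carboxylate of a methoxy(phosphono)acetic acid displaces chloride from an enantioenriched tertiary α-chloro-β-keto ester with inversion (O1–C5, setting C5). The tethered phosphonate carbanion then closes the ring onto the C4 ketone by intramolecular Horner–Wadsworth–Emmons olefination (C3=C4). The precursor is acyclic: a benzylated, catalytically chlorinated aroylacetate carrying the (R)-chromanol, which comes from a Jacobsen epoxidation.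

Key step: step 8

Remark on numbering: the butenolide atoms are numbered as a 2(5H)-furanone (O1, C2 lactone carbonyl, C3 bearing OMe, C4 bearing the aryl group, C5 quaternary). C5 is "C2" in the systematic carboxylate names below. The target is (S) at this carbon and (R) at the chromanol carbon.

Assumptions: compounds 1, 5 and 10 are taken as commercially available. The (R,R)-Mn(salen) catalyst is assumed to give the (3R,4R)-epoxide, and the ligand antipode in step 6 is chosen to give the (2R)-chloride.

**Step 1**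
Reactants: 1 2,2-dimethyl-2H-chromene-6-carbonitrile
Product: 2 (3R,4R)-3,4-epoxy-2,2-dimethylchromane-6-carbonitrile (cis-fused epoxide)
Conditions: (R,R)-Jacobsen Mn(salen)Cl (cat.), aq. NaOCl (buffered), 4-phenylpyridine N-oxide (cat.), CH2Cl2, 0 °C
Reagents that add atoms: sodium hypochlorite, [Na+].[O-]Cl
Why: Jacobsen–Katsuki epoxidation of a cis-disubstituted, aryl-conjugated alkene, the ideal substrate class; the chiral salen ligand directs oxygen transfer to one alkene face and sets C3 and C4 together.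

**Step 2**
Reactants: 2 (3R,4R)-3,4-epoxy-2,2-dimethylchromane-6-carbonitrile
Product: 3 (3R)-3-hydroxy-2,2-dimethylchromane-6-carbonitrile
Conditions: H2 (1 atm), 10% Pd/C, EtOAc, rt
Reagents that add atoms: none
Why: Pd-catalysed hydrogenolysis of an aryl epoxide should cleave only the benzylic C4–O bond, so C3 keeps its configuration, and the nitrile should survive neutral, low-pressure conditions.

**Step 3**
Reactants: 3 (3R)-3-hydroxy-2,2-dimethylchromane-6-carbonitrile
Product: 4 (3R)-3-hydroxy-2,2-dimethylchromane-6-carbaldehyde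
Conditions: DIBAL-H (2.5 equiv), CH2Cl2, −78 to 0 °C; then 1 M HCl
Reagents that add atoms: water, O
Why: DIBAL-H reduction of an aryl nitrile stops at the N-aluminated imine, which hydrolyses to the aldehyde on acidic work-up; the free hydroxyl only consumes one extra equivalent of hydride.

**Step 4**
Reactants: 5 1-[3,4-bis(benzyloxy)phenyl]ethan-1-one
Product: 6 methyl 3-[3,4-bis(benzyloxy)phenyl]-3-oxopropanoate
Conditions: NaH (2.5 equiv), dimethyl carbonate (3 equiv), THF, reflux; then aq. HCl
Reagents that add atoms: dimethyl carbonate, COC(=O)OC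
Why: crossed Claisen condensation of a methyl ketone enolate with dimethyl carbonate, driven by deprotonation of the β-keto ester formed.

**Step 5**
Reactants: 4 (3R)-3-hydroxy-2,2-dimethylchromane-6-carbaldehyde; 6 methyl 3-[3,4-bis(benzyloxy)phenyl]-3-oxopropanoate
Product: 8 methyl 3-[3,4-bis(benzyloxy)phenyl]-2-{[(3R)-3-hydroxy-2,2-dimethylchroman-6-yl]methyl}-3-oxopropanoate (C2 epimers, interconverting), via benzylidene β-keto ester 7 (not isolated)
Conditions: L-proline (20 mol %), Hantzsch ester (1.2 equiv), EtOH, 50 °C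
Reagents that add atoms: none
Why: one-pot Knoevenagel condensation and Hantzsch-ester conjugate reduction (three-component reductive alkylation); the doubly activated alkene of 7 should accept hydride as it forms, which also suppresses bis-addition, and the benzyl ethers are not touched.

**Step 6**
Reactants: 8 methyl 3-[3,4-bis(benzyloxy)phenyl]-2-{[(3R)-3-hydroxy-2,2-dimethylchroman-6-yl]methyl}-3-oxopropanoate
Product: 9 methyl (2R)-3-[3,4-bis(benzyloxy)phenyl]-2-chloro-2-{[(3R)-3-hydroxy-2,2-dimethylchroman-6-yl]methyl}-3-oxopropanoate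
Conditions: NCS (1.05 equiv), Cu(OTf)2 (10 mol %), chiral bis(oxazoline) ligand (12 mol %), CH2Cl2, 0 °C
Reagents that add atoms: N-chlorosuccinimide, O=C1CCC(=O)N1Cl
Why: catalytic enantioselective α-chlorination of a β-keto ester; the Cu(II)–bis(oxazoline) complex binds the substrate as a chelated enolate and NCS attacks the face left open by the ligand, which sets C2 as R, and the resulting tertiary chloride cannot enolise.

**Step 7**
Reactants: 10 methyl 2-(dimethoxyphosphoryl)-2-methoxyacetate
Product: 11 2-(dimethoxyphosphoryl)-2-methoxyacetic acid (racemic)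
Conditions: LiOH·H2O (1.05 equiv), THF–H2O, 0 °C; then 1 M HCl
Reagents that add atoms: lithium hydroxide, [Li+].[OH-]
Why: selective saponification of the carboxylic ester of a phosphonoacetate, since phosphonate methyl esters hydrolyse far more slowly under cold dilute hydroxide.

**Step 8**
Reactants: 9 methyl (2R)-3-[3,4-bis(benzyloxy)phenyl]-2-chloro-2-{[(3R)-3-hydroxy-2,2-dimethylchroman-6-yl]methyl}-3-oxopropanoate; 11 2-(dimethoxyphosphoryl)-2-methoxyacetic acid
Product: 13 methyl (2S)-3-[3,4-bis(benzyloxy)phenyl]-2-{[(3R)-3-hydroxy-2,2-dimethylchroman-6-yl]methyl}-4-methoxy-5-oxo-2,5-dihydrofuran-2-carboxylate, via α-acyloxy β-keto ester phosphonate 12 (not isolated)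
Conditions: 11 (1.5 equiv), Cs2CO3 (0.75 equiv), DMF, rt; add 9, rt to 40 °C; then LiCl, DBU, rt (one pot)
Reagents that add atoms: none
Why: The caesium carboxylate of 11 attacks the chlorine-bearing carbon of 9 from the face opposite chloride in an SN2 displacement accelerated by both flanking carbonyl groups, giving 12 with inversion [(2R) to (2S)]; DBU/LiCl then deprotonates the now ester-activated phosphonate carbon, which adds to the aryl ketone and collapses through the oxaphosphetane to the C3=C4 bond. The closest known reaction type is the one-pot carboxylate alkylation/intramolecular condensation of α-halo ketones to 2(5H)-furanones, here in its Horner–Wadsworth–Emmons form, combined with the known invertive substitution of tertiary α-chloro-β-keto esters. The furanone ring closes by 5-exo-trig addition of the carbanion to the ketone carbonyl followed by syn-elimination of dimethyl phosphate. The only stereocentre formed, C5 of the furanone, is controlled by the configuration of the C–Cl carbon of 9 through stereospecific inversion, and the remote chromanol centre is untouched. The step needs substitution to outrun E2 loss of HCl towards the benzylidene compound and racemisation by chloride exchange, which the weakly basic pre-formed carboxylate (no free base until 9 is consumed) and its slight excess should secure; it also needs the carbanion to choose the ketone over the methyl ester, which the higher electrophilicity of the ketone and the irreversible olefination should secure.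

**Step 9**
Reactants: 13 methyl (2S)-3-[3,4-bis(benzyloxy)phenyl]-2-{[(3R)-3-hydroxy-2,2-dimethylchroman-6-yl]methyl}-4-methoxy-5-oxo-2,5-dihydrofuran-2-carboxylate
Product: 14 methyl (2S)-3-(3,4-dihydroxyphenyl)-2-{[(3R)-3-hydroxy-2,2-dimethylchroman-6-yl]methyl}-4-methoxy-5-oxo-2,5-dihydrofuran-2-carboxylate
Conditions: H2 (1 atm), 10% Pd/C, EtOAc–MeOH, rt
Reagents that add atoms: none
Why: hydrogenolysis of the two aryl benzyl ethers; the tetrasubstituted, conjugated and hindered furanone double bond and the non-benzylic C5–O bond should resist these mild conditions, and no stereocentre is affected.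

**Compound list**
1 | 2,2-dimethyl-2H-chromene-6-carbonitrile | CC1(C)C=Cc2cc(C#N)ccc2O1 | starting material
2 | (3R,4R)-3,4-epoxy-2,2-dimethylchromane-6-carbonitrile | N#Cc1ccc2c(c1)[C@H]3O[C@H]3C(C)(C)O2 | intermediate
3 | (3R)-3-hydroxy-2,2-dimethylchromane-6-carbonitrile | N#Cc1ccc2c(c1)C[C@@H](O)C(C)(C)O2 | intermediate
4 | (3R)-3-hydroxy-2,2-dimethylchromane-6-carbaldehyde | O=Cc1ccc2c(c1)C[C@@H](O)C(C)(C)O2 | intermediate
5 | 1-[3,4-bis(benzyloxy)phenyl]ethan-1-one | CC(=O)c1ccc(OCc2ccccc2)c(OCc2ccccc2)c1 | starting material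
6 | methyl 3-[3,4-bis(benzyloxy)phenyl]-3-oxopropanoate | COC(=O)CC(=O)c1ccc(OCc2ccccc2)c(OCc2ccccc2)c1 | intermediate
7 | methyl 2-[3,4-bis(benzyloxy)benzoyl]-3-[(3R)-3-hydroxy-2,2-dimethylchroman-6-yl]prop-2-enoate (E/Z mixture, not isolated) | COC(=O)C(=Cc1ccc2c(c1)C[C@@H](O)C(C)(C)O2)C(=O)c1ccc(OCc2ccccc2)c(OCc2ccccc2)c1 | intermediate
8 | methyl 3-[3,4-bis(benzyloxy)phenyl]-2-{[(3R)-3-hydroxy-2,2-dimethylchroman-6-yl]methyl}-3-oxopropanoate | COC(=O)C(Cc1ccc2c(c1)C[C@@H](O)C(C)(C)O2)C(=O)c1ccc(OCc2ccccc2)c(OCc2ccccc2)c1 | intermediate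
9 | methyl (2R)-3-[3,4-bis(benzyloxy)phenyl]-2-chloro-2-{[(3R)-3-hydroxy-2,2-dimethylchroman-6-yl]methyl}-3-oxopropanoate | COC(=O)[C@](Cc1ccc2c(c1)C[C@@H](O)C(C)(C)O2)(Cl)C(=O)c1ccc(OCc2ccccc2)c(OCc2ccccc2)c1 | intermediate
10 | methyl 2-(dimethoxyphosphoryl)-2-methoxyacetate | COC(=O)C(OC)P(=O)(OC)OC | starting material
11 | 2-(dimethoxyphosphoryl)-2-methoxyacetic acid | COC(C(=O)O)P(=O)(OC)OC | intermediate
12 | methyl (2S)-3-[3,4-bis(benzyloxy)phenyl]-2-{[2-(dimethoxyphosphoryl)-2-methoxyacetyl]oxy}-2-{[(3R)-3-hydroxy-2,2-dimethylchroman-6-yl]methyl}-3-oxopropanoate (mixture at the phosphonate carbon, not isolated) | COC(=O)[C@@](Cc1ccc2c(c1)C[C@@H](O)C(C)(C)O2)(OC(=O)C(OC)P(=O)(OC)OC)C(=O)c1ccc(OCc2ccccc2)c(OCc2ccccc2)c1 | intermediate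
13 | methyl (2S)-3-[3,4-bis(benzyloxy)phenyl]-2-{[(3R)-3-hydroxy-2,2-dimethylchroman-6-yl]methyl}-4-methoxy-5-oxo-2,5-dihydrofuran-2-carboxylate | COC(=O)[C@@]1(Cc2ccc3c(c2)C[C@@H](O)C(C)(C)O3)OC(=O)C(OC)=C1c1ccc(OCc2ccccc2)c(OCc2ccccc2)c1 | intermediate
14 | methyl (2S)-3-(3,4-dihydroxyphenyl)-2-{[(3R)-3-hydroxy-2,2-dimethylchroman-6-yl]methyl}-4-methoxy-5-oxo-2,5-dihydrofuran-2-carboxylate | COC(=O)[C@@]1(Cc2ccc3c(c2)C[C@@H](O)C(C)(C)O3)OC(=O)C(OC)=C1c1ccc(O)c(O)c1 | target

**Step count.** Total: 9 steps. Longest linear sequence: 7 steps (steps 1, 2, 3, 5, 6, 8, 9).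

**Steps most likely to fail**

Step 8. Substitution at the congested tertiary carbon may be slow, so that base-induced loss of HCl towards the benzylidene compound or erosion of configuration by chloride exchange competes. The fallback installs O1 by hydroxylation and closes the ring from the ester. It sets out from 8. Silylation (TBSCl, imidazole, DMF) should give the tert-butyldimethylsilyl ether of 8 F1. Catalytic asymmetric α-hydroxylation (cinchona-derived phase-transfer catalyst, cumene hydroperoxide) should give the (2S)-tertiary alcohol F2. Acylation of the tertiary hydroxyl with 11 (DCC, DMAP) should give the silylated analogue of 12 F3. LiCl/DBU olefination should give the silyl ether of 13 F4, and HF·pyridine returns the route to 13.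

Step 6. Facial selectivity in the chlorination of an acyclic methyl β-keto ester enolate may be poor. The fallback gives up catalyst control and sets out from 8. Chlorination with NCS without ligand should give 9 together with its (2S)-epimer F5. The mixture is taken through step 8, where F5 should react via the (2R)-epimer of 12 F6 to the C5-epimer of 13 F7. Because of the (3R)-chromanol centre, 13 and F7 are diastereomers, and preparative HPLC should deliver 13, where the route is rejoined.

Step 5. Condensation of the electron-rich aldehyde may stall, or a second β-keto ester may add to 7 before hydride transfer. The fallback is a classical C-alkylation and sets out from 4. NaBH4 reduction should give (3R)-6-(hydroxymethyl)-2,2-dimethylchroman-3-ol F8. Selective Appel bromination of the primary benzylic hydroxyl (CBr4, PPh3, 0 °C) should give (3R)-6-(bromomethyl)-2,2-dimethylchroman-3-ol F9. Alkylation of 6 with F9 (K2CO3, acetone) returns the route to 8.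

**Further compounds**
F1 | step 8 | methyl 3-[3,4-bis(benzyloxy)phenyl]-2-{[(3R)-3-(tert-butyldimethylsilyloxy)-2,2-dimethylchroman-6-yl]methyl}-3-oxopropanoate | COC(=O)C(Cc1ccc2c(c1)C[C@@H](O[Si](C)(C)C(C)(C)C)C(C)(C)O2)C(=O)c1ccc(OCc2ccccc2)c(OCc2ccccc2)c1
F2 | step 8 | methyl (2S)-3-[3,4-bis(benzyloxy)phenyl]-2-{[(3R)-3-(tert-butyldimethylsilyloxy)-2,2-dimethylchroman-6-yl]methyl}-2-hydroxy-3-oxopropanoate | COC(=O)[C@@](Cc1ccc2c(c1)C[C@@H](O[Si](C)(C)C(C)(C)C)C(C)(C)O2)(O)C(=O)c1ccc(OCc2ccccc2)c(OCc2ccccc2)c1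
F3 | step 8 | methyl (2S)-3-[3,4-bis(benzyloxy)phenyl]-2-{[(3R)-3-(tert-butyldimethylsilyloxy)-2,2-dimethylchroman-6-yl]methyl}-2-{[2-(dimethoxyphosphoryl)-2-methoxyacetyl]oxy}-3-oxopropanoate | COC(=O)[C@@](Cc1ccc2c(c1)C[C@@H](O[Si](C)(C)C(C)(C)C)C(C)(C)O2)(OC(=O)C(OC)P(=O)(OC)OC)C(=O)c1ccc(OCc2ccccc2)c(OCc2ccccc2)c1
F4 | step 8 | methyl (2S)-3-[3,4-bis(benzyloxy)phenyl]-2-{[(3R)-3-(tert-butyldimethylsilyloxy)-2,2-dimethylchroman-6-yl]methyl}-4-methoxy-5-oxo-2,5-dihydrofuran-2-carboxylate | COC(=O)[C@@]1(Cc2ccc3c(c2)C[C@@H](O[Si](C)(C)C(C)(C)C)C(C)(C)O3)OC(=O)C(OC)=C1c1ccc(OCc2ccccc2)c(OCc2ccccc2)c1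
F5 | step 6 | methyl (2S)-3-[3,4-bis(benzyloxy)phenyl]-2-chloro-2-{[(3R)-3-hydroxy-2,2-dimethylchroman-6-yl]methyl}-3-oxopropanoate | COC(=O)[C@@](Cc1ccc2c(c1)C[C@@H](O)C(C)(C)O2)(Cl)C(=O)c1ccc(OCc2ccccc2)c(OCc2ccccc2)c1
F6 | step 6 | methyl (2R)-3-[3,4-bis(benzyloxy)phenyl]-2-{[2-(dimethoxyphosphoryl)-2-methoxyacetyl]oxy}-2-{[(3R)-3-hydroxy-2,2-dimethylchroman-6-yl]methyl}-3-oxopropanoate | COC(=O)[C@](Cc1ccc2c(c1)C[C@@H](O)C(C)(C)O2)(OC(=O)C(OC)P(=O)(OC)OC)C(=O)c1ccc(OCc2ccccc2)c(OCc2ccccc2)c1
F7 | step 6 | methyl (2R)-3-[3,4-bis(benzyloxy)phenyl]-2-{[(3R)-3-hydroxy-2,2-dimethylchroman-6-yl]methyl}-4-methoxy-5-oxo-2,5-dihydrofuran-2-carboxylate | COC(=O)[C@]1(Cc2ccc3c(c2)C[C@@H](O)C(C)(C)O3)OC(=O)C(OC)=C1c1ccc(OCc2ccccc2)c(OCc2ccccc2)c1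
F8 | step 5 | (3R)-6-(hydroxymethyl)-2,2-dimethylchroman-3-ol | OCc1ccc2c(c1)C[C@@H](O)C(C)(C)O2
F9 | step 5 | (3R)-6-(bromomethyl)-2,2-dimethylchroman-3-ol | BrCc1ccc2c(c1)C[C@@H](O)C(C)(C)O2
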